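**Assumption:** perrottetin F has no stereocentre and no stereogenic axis, so it is achiral and no asymmetric step is needed; the only stereo-elements in the route are alkene geometries that are erased by hydrogenation.

## Retrosynthetic overview

1. No ring is constructed: the four benzene rings are bought as 3-hydroxy-4,5-dimethoxybenzaldehyde 1 (ring C), (3-methoxyphenyl)acetic acid 2 (rings A and D, used twice) and 4-fluorobenzaldehyde 3 (ring B). The target comes from its tetramethyl ether by fourfold O-demethylation.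
2. Each ArCH2–CH2Ar' bridge ⇐ stilbene ⇐ α-aryl cinnamic acid ⇐ ArCHO + acid 2 by a Perkin-type aldol condensation (the key C–C bonds), followed by decarboxylation and hydrogenation.
3. Diaryl ether (ring B–O–ring C) ⇐ the ring C/D bibenzyl phenol + 3 by SNAr, which also brings in the aldehyde for the second condensation.
4. Order of assembly: ring C + ring D (first bridge), then ring B onto ring C (ether), then ring A onto ring B (second bridge), then deprotection.

## Route

Step 1
Reactants: 1 3-hydroxy-4,5-dimethoxybenzaldehyde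
Product: 4 3-(benzyloxy)-4,5-dimethoxybenzaldehyde
Conditions: BnBr (1.1 equiv), K2CO3, DMF, 60 °C
Reagents that add atoms: benzyl bromide, BrCc1ccccc1
Why: Williamson ether synthesis (SN2 of the phenoxide on a benzylic bromide) masks the only free phenol so that it cannot be acetylated or interfere in the condensation and decarboxylation, and the benzyl group is later removed in the same hydrogenation that saturates the first stilbene.

Step 2
Reactants: 4 3-(benzyloxy)-4,5-dimethoxybenzaldehyde; 2 (3-methoxyphenyl)acetic acid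
Product: 5 (2E)-3-[3-(benzyloxy)-4,5-dimethoxyphenyl]-2-(3-methoxyphenyl)prop-2-enoic acid
Conditions: Ac2O, Et3N, 120 °C, 8 h; then H2O, aq. HCl
Reagents that add atoms: none
Why: Perkin (Oglialoro) condensation, an intermolecular aldol-type condensation in which the enolised, anhydride-activated arylacetic acid adds to the non-enolisable aldehyde and Ac2O drives the dehydration, gives the thermodynamically preferred (E)-acid (aryl groups cis) without creating a stereocentre.

Step 3
Reactants: 5 (2E)-3-[3-(benzyloxy)-4,5-dimethoxyphenyl]-2-(3-methoxyphenyl)prop-2-enoic acid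
Product: 6 1-(benzyloxy)-2,3-dimethoxy-5-[(Z)-2-(3-methoxyphenyl)ethenyl]benzene
Conditions: Cu powder, quinoline, 210 °C; then 2 M HCl wash
Reagents that add atoms: none
Why: Copper-mediated protodecarboxylation of an α-aryl cinnamic acid proceeds with retention at the vinyl carbon to give mainly the (Z)-stilbene, and any (E)-isomer is harmless because the double bond is hydrogenated next.

Step 4
Reactants: 6 1-(benzyloxy)-2,3-dimethoxy-5-[(Z)-2-(3-methoxyphenyl)ethenyl]benzene
Product: 8 2,3-dimethoxy-5-[2-(3-methoxyphenyl)ethyl]phenol, via O-benzyl bibenzyl 7 (not isolated)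
Conditions: H2 (1 atm), 10% Pd/C, EtOAc/EtOH, rt
Reagents that add atoms: none
Why: Heterogeneous catalytic hydrogenation saturates the stilbene C=C and then hydrogenolyses the benzyl ether in the same pot, which erases the alkene geometry, creates no stereocentre and unveils the ring C phenol.

Step 5
Reactants: 8 2,3-dimethoxy-5-[2-(3-methoxyphenyl)ethyl]phenol; 3 4-fluorobenzaldehyde
Product: 9 4-{2,3-dimethoxy-5-[2-(3-methoxyphenyl)ethyl]phenoxy}benzaldehyde
Conditions: K2CO3, DMAc, 140 °C, argon
Reagents that add atoms: none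
Why: Nucleophilic aromatic substitution (SNAr) works because the para-formyl group activates the C–F bond towards the electron-rich phenoxide of 8, and it installs the diaryl ether together with the aldehyde needed for the second condensation.

Step 6
Reactants: 9 4-{2,3-dimethoxy-5-[2-(3-methoxyphenyl)ethyl]phenoxy}benzaldehyde; 2 (3-methoxyphenyl)acetic acid
Product: 10 (2E)-3-(4-{2,3-dimethoxy-5-[2-(3-methoxyphenyl)ethyl]phenoxy}phenyl)-2-(3-methoxyphenyl)prop-2-enoic acid
Conditions: Ac2O, Et3N, 120 °C, 12 h; then H2O, aq. HCl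
Reagents that add atoms: none
Why: A second Perkin (Oglialoro) aldol-type condensation joins ring A to ring B exactly as in step 2, the ethers and the saturated bridge being inert to Ac2O and Et3N, and again gives the (E)-acid with no stereocentre.

Step 7
Reactants: 10 (2E)-3-(4-{2,3-dimethoxy-5-[2-(3-methoxyphenyl)ethyl]phenoxy}phenyl)-2-(3-methoxyphenyl)prop-2-enoic acid
Product: 11 1,2-dimethoxy-5-[2-(3-methoxyphenyl)ethyl]-3-{4-[(Z)-2-(3-methoxyphenyl)ethenyl]phenoxy}benzene
Conditions: Cu powder, quinoline, 210 °C; then 2 M HCl wash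
Reagents that add atoms: none
Why: Copper-mediated protodecarboxylation as in step 3 removes the carboxyl group, the diaryl ether and methyl ethers being stable to these conditions, and the Z/E ratio is irrelevant for the next step.

Step 8
Reactants: 11 1,2-dimethoxy-5-[2-(3-methoxyphenyl)ethyl]-3-{4-[(Z)-2-(3-methoxyphenyl)ethenyl]phenoxy}benzene
Product: 12 1,2-dimethoxy-5-[2-(3-methoxyphenyl)ethyl]-3-{4-[2-(3-methoxyphenyl)ethyl]phenoxy}benzene
Conditions: H2 (1 atm), 10% Pd/C, EtOAc, rt
Reagents that add atoms: none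
Why: Catalytic hydrogenation of the disubstituted stilbene is fast and chemoselective, since diaryl and methyl ethers are not hydrogenolysed, and it completes the second bibenzyl bridge without a stereocentre.

Step 9
Reactants: 12 1,2-dimethoxy-5-[2-(3-methoxyphenyl)ethyl]-3-{4-[2-(3-methoxyphenyl)ethyl]phenoxy}benzene
Product: 13 perrottetin F
Conditions: BBr3 (8 equiv), CH2Cl2, −78 °C to rt; then H2O
Reagents that add atoms: none
Why: Lewis acid-mediated aryl methyl ether cleavage (BBr3 activates each methoxy oxygen and bromide removes the methyl group by SN2) frees all four phenols after hydrolytic work-up, while the diaryl ether and the CH2CH2 bridges are untouched.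

## Compound list

1 | 3-hydroxy-4,5-dimethoxybenzaldehyde | O=Cc1cc(O)c(OC)c(OC)c1 | starting material
2 | (3-methoxyphenyl)acetic acid | COc1cccc(CC(=O)O)c1 | starting material
3 | 4-fluorobenzaldehyde | O=Cc1ccc(F)cc1 | starting material
4 | 3-(benzyloxy)-4,5-dimethoxybenzaldehyde | O=Cc1cc(OCc2ccccc2)c(OC)c(OC)c1 | intermediate
5 | (2E)-3-[3-(benzyloxy)-4,5-dimethoxyphenyl]-2-(3-methoxyphenyl)prop-2-enoic acid | OC(=O)/C(c1cccc(OC)c1)=C/c1cc(OCc2ccccc2)c(OC)c(OC)c1 | intermediate
6 | 1-(benzyloxy)-2,3-dimethoxy-5-[(Z)-2-(3-methoxyphenyl)ethenyl]benzene (major isomer; minor E isomer converges in step 4) | COc1cccc(/C=C\c2cc(OCc3ccccc3)c(OC)c(OC)c2)c1 | intermediate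
7 | 1-(benzyloxy)-2,3-dimethoxy-5-[2-(3-methoxyphenyl)ethyl]benzene (O-benzyl bibenzyl, not isolated) | COc1cccc(CCc2cc(OCc3ccccc3)c(OC)c(OC)c2)c1 | intermediate
8 | 2,3-dimethoxy-5-[2-(3-methoxyphenyl)ethyl]phenol | COc1cccc(CCc2cc(O)c(OC)c(OC)c2)c1 | intermediate
9 | 4-{2,3-dimethoxy-5-[2-(3-methoxyphenyl)ethyl]phenoxy}benzaldehyde | COc1cccc(CCc2cc(Oc3ccc(C=O)cc3)c(OC)c(OC)c2)c1 | intermediate
10 | (2E)-3-(4-{2,3-dimethoxy-5-[2-(3-methoxyphenyl)ethyl]phenoxy}phenyl)-2-(3-methoxyphenyl)prop-2-enoic acid | OC(=O)/C(c1cccc(OC)c1)=C/c1ccc(Oc2cc(CCc3cccc(OC)c3)cc(OC)c2OC)cc1 | intermediate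
11 | 1,2-dimethoxy-5-[2-(3-methoxyphenyl)ethyl]-3-{4-[(Z)-2-(3-methoxyphenyl)ethenyl]phenoxy}benzene (major isomer; minor E isomer converges in step 8) | COc1cccc(/C=C\c2ccc(Oc3cc(CCc4cccc(OC)c4)cc(OC)c3OC)cc2)c1 | intermediate
12 | 1,2-dimethoxy-5-[2-(3-methoxyphenyl)ethyl]-3-{4-[2-(3-methoxyphenyl)ethyl]phenoxy}benzene (perrottetin F tetramethyl ether) | COc1cccc(CCc2ccc(Oc3cc(CCc4cccc(OC)c4)cc(OC)c3OC)cc2)c1 | intermediate
13 | perrottetin F, 5-[2-(3-hydroxyphenyl)ethyl]-3-{4-[2-(3-hydroxyphenyl)ethyl]phenoxy}benzene-1,2-diol (achiral) | Oc1cccc(CCc2ccc(Oc3cc(CCc4cccc(O)c4)cc(O)c3O)cc2)c1 | target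

## Step count and risks

Total step count: 9. Longest linear sequence: 9 steps (1 to 13); acid 2 and aldehyde 3 are bought and used directly.

The three steps most likely to fail:

**Step 7** (thermal Cu/quinoline decarboxylation on the most advanced acid; risk of incomplete reaction or tar at 210 °C). The fallback sets out from 10 and comes back at 12, so step 8 is skipped. Acid 10 is hydrogenated (H2, 10% Pd/C, EtOAc/MeOH) to racemic 3-(4-{2,3-dimethoxy-5-[2-(3-methoxyphenyl)ethyl]phenoxy}phenyl)-2-(3-methoxyphenyl)propanoic acid F1. This is esterified with N-hydroxyphthalimide and N,N'-diisopropylcarbodiimide (DMAP cat., CH2Cl2, rt) to the redox-active ester 1,3-dioxoisoindolin-2-yl 3-(4-{2,3-dimethoxy-5-[2-(3-methoxyphenyl)ethyl]phenoxy}phenyl)-2-(3-methoxyphenyl)propanoate F2. Radical reductive decarboxylation of F2 (NiCl2·6H2O and 4,4'-di-tert-butyl-2,2'-bipyridine as catalyst, Zn, PhSiH3, THF/DMF/i-PrOH, 40 °C) replaces the carboxyl by hydrogen through the benzylic radical. The transient stereocentre of F1 disappears and the product is 12.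

**Step 6** (Perkin condensation on a 4-aryloxybenzaldehyde, which is electron-rich and less electrophilic than aldehyde 4; risk of low conversion). The fallback sets out from 9 and comes back at 10, replacing the one-pot condensation by a directed aldol with separate dehydration. The lithium enolate of commercial methyl (3-methoxyphenyl)acetate (LDA, THF, −78 °C) is added to aldehyde 9 to give methyl 3-(4-{2,3-dimethoxy-5-[2-(3-methoxyphenyl)ethyl]phenoxy}phenyl)-3-hydroxy-2-(3-methoxyphenyl)propanoate F3 (racemic syn/anti mixture). Acid-catalysed dehydration (TsOH·H2O, toluene, reflux, Dean–Stark) gives methyl (2E)-3-(4-{2,3-dimethoxy-5-[2-(3-methoxyphenyl)ethyl]phenoxy}phenyl)-2-(3-methoxyphenyl)prop-2-enoate F4. Saponification (LiOH, THF/MeOH/H2O, 60 °C; then aq. HCl) returns acid 10; any Z-isomer can be carried on because both isomers converge at 12.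

**Step 5** (SNAr at 140 °C with a base-sensitive aldehyde as electrophile and an ortho-substituted phenoxide). The fallback sets out from 8 and comes back at 9, changing the C–O bond formation to a copper-catalysed Ullmann-type coupling with a protected aldehyde. Phenol 8 is coupled with commercial 2-(4-bromophenyl)-1,3-dioxolane (CuI 10 mol %, N,N-dimethylglycine hydrochloride, Cs2CO3, 1,4-dioxane, 90 °C) to give 2-(4-{2,3-dimethoxy-5-[2-(3-methoxyphenyl)ethyl]phenoxy}phenyl)-1,3-dioxolane F5. Acetal hydrolysis (1 M HCl, THF, rt) gives aldehyde 9.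

Further compounds
F1 | step 7 | racemic 3-(4-{2,3-dimethoxy-5-[2-(3-methoxyphenyl)ethyl]phenoxy}phenyl)-2-(3-methoxyphenyl)propanoic acid | OC(=O)C(c1cccc(OC)c1)Cc1ccc(Oc2cc(CCc3cccc(OC)c3)cc(OC)c2OC)cc1
F2 | step 7 | racemic 1,3-dioxoisoindolin-2-yl 3-(4-{2,3-dimethoxy-5-[2-(3-methoxyphenyl)ethyl]phenoxy}phenyl)-2-(3-methoxyphenyl)propanoate | O=C(ON1C(=O)c2ccccc2C1=O)C(c1cccc(OC)c1)Cc1ccc(Oc2cc(CCc3cccc(OC)c3)cc(OC)c2OC)cc1
F3 | step 6 | methyl 3-(4-{2,3-dimethoxy-5-[2-(3-methoxyphenyl)ethyl]phenoxy}phenyl)-3-hydroxy-2-(3-methoxyphenyl)propanoate (racemic syn/anti mixture) | COC(=O)C(c1cccc(OC)c1)C(O)c1ccc(Oc2cc(CCc3cccc(OC)c3)cc(OC)c2OC)cc1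
F4 | step 6 | methyl (2E)-3-(4-{2,3-dimethoxy-5-[2-(3-methoxyphenyl)ethyl]phenoxy}phenyl)-2-(3-methoxyphenyl)prop-2-enoate | COC(=O)/C(c1cccc(OC)c1)=C/c1ccc(Oc2cc(CCc3cccc(OC)c3)cc(OC)c2OC)cc1
F5 | step 5 | 2-(4-{2,3-dimethoxy-5-[2-(3-methoxyphenyl)ethyl]phenoxy}phenyl)-1,3-dioxolane | COc1cccc(CCc2cc(Oc3ccc(C4OCCO4)cc3)c(OC)c(OC)c2)c1
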